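The central pyrrole is cut at N1–C5 and C4–C5, so that C5 and its acetyl group arrive as the single carbon of an acetonyl sulfonium ylide. The feature exploited is that C5 lies between N1 and C4 of the pyrrole ring and carries an acidifying ketone. The partner is an N-tosyl 1-azadiene, N1=C2(CO2Et)–C3(indolyl)=C4H(indolyl), that already holds the ester and both N-tosylindole rings. In one flask, conjugate addition, ring closure with loss of dimethyl sulfide and base-induced loss of sulfinate give the fully substituted aromatic pyrrole. The azadiene comes from Wittig olefination, bromination, Suzuki coupling and sulfonamide condensation; one hydrolysis then finishes the target.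

Key step: step 7

Remarks on the chemistry
- The ester alkyl group is a spectator. Ethyl is used throughout because the three-carbon Wittig reagent is sold as its ethyl ester.
- An aldol or Knoevenagel union of an indol-3-ylpyruvate ester with the aldehyde is avoided. The β-hydroxy adducts of arylpyruvates close onto their own ester to give 3-hydroxyfuran-2(5H)-ones instead of dehydrating. N-tosylation of such a pyruvate also competes with O-sulfonylation of its enol.
- N-Sulfonyl ketimines invert readily at nitrogen, so the C=N geometry written for the azadiene is nominal. The C3=C4 geometry is lost in the key step.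

Step 1
Reactants: 1 indole-3-carbaldehyde
Product: 2 1-tosylindole-3-carbaldehyde
Conditions: TsCl, Et3N, DMAP (cat.), CH2Cl2, 0 °C to rt
Reagents that add atoms: p-toluenesulfonyl chloride, Cc1ccc(cc1)S(=O)(=O)Cl
Why: Routine N-sulfonylation of an acidic 3-acylindole N–H, in which the tosyl group switches off the vinylogous-amide donation of the indole so that the aldehyde, and later C4 of the azadiene, react as ordinary aryl-substituted electrophiles.

Step 2
Reactants: 2 1-tosylindole-3-carbaldehyde; 3 ethyl 2-oxo-3-(triphenylphosphoranylidene)propanoate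
Product: 4 ethyl (E)-2-oxo-4-(1-tosylindol-3-yl)but-3-enoate
Conditions: toluene, 80 °C
Reagents that add atoms: none
Why: Wittig olefination with a carbonyl-stabilised ylide should give the E-enone without added base, which spares the hydroxide-labile N-tosyl group that a classical pyruvate aldol condensation would strip.

Step 3
Reactants: 4 ethyl (E)-2-oxo-4-(1-tosylindol-3-yl)but-3-enoate
Product: 6 ethyl (Z)-3-bromo-2-oxo-4-(1-tosylindol-3-yl)but-3-enoate, via dibromide 5 (not isolated)
Conditions: Br2, CH2Cl2, 0 °C; then Et3N, 0 °C to rt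
Reagents that add atoms: bromine, BrBr
Why: Bromine addition followed by dehydrobromination is the standard route to α-bromoenones, since the exocyclic alkene is the vinylogous enamine terminus and hence the most nucleophilic π-bond, and Et3N then removes the acidic C3 proton and expels the benzylic C4 bromide to leave the Z-bromide.

Step 4
Reactants: 6 ethyl (Z)-3-bromo-2-oxo-4-(1-tosylindol-3-yl)but-3-enoate; 7 (1-tosylindol-3-yl)boronic acid
Product: 8 ethyl (E)-2-oxo-3,4-bis(1-tosylindol-3-yl)but-3-enoate
Conditions: Pd(OAc)2 (cat.), SPhos (cat.), K3PO4, toluene (trace H2O), 70 °C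
Reagents that add atoms: none
Why: In this Suzuki–Miyaura coupling the electron-poor α-bromoenone adds quickly to zerovalent palladium and couples with retention, so the C3 indole is installed without passing through a β-hydroxy ester that could lactonise, and the nearly anhydrous phosphate base protects the α-keto ester.

Step 5
Reactants: 8 ethyl (E)-2-oxo-3,4-bis(1-tosylindol-3-yl)but-3-enoate; 9 p-toluenesulfonamide
Product: 10 ethyl (3E)-2-(tosylimino)-3,4-bis(1-tosylindol-3-yl)but-3-enoate
Conditions: TiCl4, Et3N, CH2Cl2, 0 °C to reflux; filtration through Celite, used without chromatography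
Reagents that add atoms: none
Why: TiCl4-mediated dehydrative condensation of a sulfonamide with a non-enolisable, highly electrophilic α-keto ester is the established entry to 2-alkoxycarbonyl N-sulfonyl 1-azadienes, with titanium serving as both chelating Lewis acid and water scavenger.

Step 6
Reactants: 11 chloroacetone
Product: 12 dimethyl(2-oxopropyl)sulfonium chloride
Conditions: Me2S, acetone, rt
Reagents that add atoms: dimethyl sulfide, CSC
Why: SN2 alkylation of dimethyl sulfide by an activated α-chloroketone should give the sulfonium salt as a precipitate that needs no chromatography.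

Step 7
Reactants: 10 ethyl (3E)-2-(tosylimino)-3,4-bis(1-tosylindol-3-yl)but-3-enoate; 12 dimethyl(2-oxopropyl)sulfonium chloride
Product: 15 ethyl 5-acetyl-3,4-bis(1-tosylindol-3-yl)-1H-pyrrole-2-carboxylate, via sulfonium ylide 13 (not isolated), via N-tosyl dihydropyrrole 14 (not isolated)
Conditions: K2CO3, 4 Å MS, MeCN, 0 °C to rt; then DBU, 60 °C
Reagents that add atoms: none
Why: K2CO3 deprotonates salt 12 to ylide 13, whose carbon adds in Michael fashion to C4 of azadiene 10 (new C4–C5 bond), leaving a betaine whose negative charge is shared by N1, C3 and the C2 ester. The sulfonamide nitrogen then pushes dimethyl sulfide off C5 in a 5-exo-tet SN2 closure (new N1–C5 bond) that forms the five-membered ring as dihydropyrrole 14. C4 and C5 of 14 are transient stereocentres, expected trans because the acetyl group avoids the C4 indole during closure, and both vanish when DBU takes the C5 proton next to the acetyl group, expels p-toluenesulfinate from N1 (E1cB) and the 3H-pyrrole so formed tautomerises to aromatic, achiral 15. The closest known reaction type is the formal [4+1] annulation of carbonyl-stabilised sulfur ylides with α,β-unsaturated N-sulfonyl imines to 2,3-dihydropyrroles, coupled with base-induced desulfinative aromatisation. Two selectivities are needed, 1,4- over 1,2-attack and N- over C3-closure: a stabilised ylide adds reversibly, C2 is a crowded, fully substituted ketimine carbon, and the sulfonyl and ester groups polarise the diene towards C4, while closure at C3 would have to build a strained ring with a quaternary carbon flanked by two indoles. The N-tosyl groups keep both indoles from donating into the diene, and either C3=C4 geometry leads to the same product because that geometry is erased on addition.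

Step 8
Reactants: 15 ethyl 5-acetyl-3,4-bis(1-tosylindol-3-yl)-1H-pyrrole-2-carboxylate
Product: 16 5-acetyl-3,4-di(1H-indol-3-yl)-1H-pyrrole-2-carboxylic acid (target)
Conditions: KOH (aq., excess), 1,4-dioxane, 90 °C; then 1 M HCl, 0 °C, to pH 3
Reagents that add atoms: potassium hydroxide, [K+].[OH-]
Why: Alkaline hydrolysis cleaves both indole N–S bonds by attack at sulfur and saponifies the ester in one operation while the acetyl group is shielded within the electron-rich pyrrolide anion, the alcohol-free medium prevents formation of alkyl tosylates that could N-alkylate the indolide or pyrrolide anions, and cold, mild acidification guards the pyrrole-2-carboxylic acid against decarboxylation.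

Compound list
1 | indole-3-carbaldehyde | O=Cc1c[nH]c2ccccc12 | starting material
2 | 1-tosylindole-3-carbaldehyde | O=Cc1cn(S(=O)(=O)c2ccc(C)cc2)c2ccccc12 | intermediate
3 | ethyl 2-oxo-3-(triphenylphosphoranylidene)propanoate | CCOC(=O)C(=O)C=P(c1ccccc1)(c1ccccc1)c1ccccc1 | starting material
4 | ethyl (E)-2-oxo-4-(1-tosylindol-3-yl)but-3-enoate | CCOC(=O)C(=O)/C=C/c1cn(S(=O)(=O)c2ccc(C)cc2)c2ccccc12 | intermediate
5 | ethyl 3,4-dibromo-2-oxo-4-(1-tosylindol-3-yl)butanoate (racemic; configuration not controlled and lost on elimination) | CCOC(=O)C(=O)C(Br)C(Br)c1cn(S(=O)(=O)c2ccc(C)cc2)c2ccccc12 | intermediate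
6 | ethyl (Z)-3-bromo-2-oxo-4-(1-tosylindol-3-yl)but-3-enoate | CCOC(=O)C(=O)/C(Br)=C/c1cn(S(=O)(=O)c2ccc(C)cc2)c2ccccc12 | intermediate
7 | (1-tosylindol-3-yl)boronic acid | OB(O)c1cn(S(=O)(=O)c2ccc(C)cc2)c2ccccc12 | starting material
8 | ethyl (E)-2-oxo-3,4-bis(1-tosylindol-3-yl)but-3-enoate | CCOC(=O)C(=O)/C(c1cn(S(=O)(=O)c2ccc(C)cc2)c2ccccc12)=C/c1cn(S(=O)(=O)c2ccc(C)cc2)c2ccccc12 | intermediate
9 | p-toluenesulfonamide | Cc1ccc(S(N)(=O)=O)cc1 | starting material
10 | ethyl (3E)-2-(tosylimino)-3,4-bis(1-tosylindol-3-yl)but-3-enoate (C=N geometry nominal) | CCOC(=O)/C(=N/S(=O)(=O)c1ccc(C)cc1)/C(c1cn(S(=O)(=O)c2ccc(C)cc2)c2ccccc12)=C/c1cn(S(=O)(=O)c2ccc(C)cc2)c2ccccc12 | intermediate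
11 | chloroacetone | CC(=O)CCl | starting material
12 | dimethyl(2-oxopropyl)sulfonium chloride | CC(=O)C[S+](C)C.[Cl-] | intermediate
13 | dimethylsulfonium acetonylide | CC(=O)[CH-][S+](C)C | intermediate
14 | ethyl trans-5-acetyl-1-tosyl-3,4-bis(1-tosylindol-3-yl)-4,5-dihydro-1H-pyrrole-2-carboxylate (racemic, one enantiomer drawn) | CCOC(=O)C1=C(c2cn(S(=O)(=O)c3ccc(C)cc3)c3ccccc23)[C@@H](c2cn(S(=O)(=O)c3ccc(C)cc3)c3ccccc23)[C@H](C(C)=O)N1S(=O)(=O)c1ccc(C)cc1 | intermediate
15 | ethyl 5-acetyl-3,4-bis(1-tosylindol-3-yl)-1H-pyrrole-2-carboxylate | CCOC(=O)c1[nH]c(C(C)=O)c(-c2cn(S(=O)(=O)c3ccc(C)cc3)c3ccccc23)c1-c1cn(S(=O)(=O)c2ccc(C)cc2)c2ccccc12 | intermediate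
16 | 5-acetyl-3,4-di(1H-indol-3-yl)-1H-pyrrole-2-carboxylic acid (CNP0301407.0, no stereocentre) | CC(=O)c1[nH]c(C(=O)O)c(-c2c[nH]c3ccccc23)c1-c1c[nH]c2ccccc12 | target

Total step count: 8
Longest linear sequence: 7 (steps 1, 2, 3, 4, 5, 7, 8)

Steps most likely to fail

1. Step 7. The ylide may attack the imine carbon instead of C4, or the betaine may close through C3. Proton transfer inside the betaine may also park the material as a new stabilised ylide. Crowding of C4 by the twisted C3 indole slows the wanted addition and gives these processes time. The fallback sets out from 8 and comes back at 15. It brings C5 in as nitromethane and adds the acetyl group last.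
   - Base-catalysed Michael addition of nitromethane to 8 (DBU cat., MeCN, rt) should give ethyl 5-nitro-2-oxo-3,4-bis(1-tosylindol-3-yl)pentanoate F1.
   - Reduction of the nitro group (Fe, AcOH, 60 °C), with spontaneous condensation of the amine onto the ketone, should give ethyl 3,4-bis(1-tosylindol-3-yl)-3,4-dihydro-2H-pyrrole-5-carboxylate F2.
   - Dehydrogenation with DDQ (toluene, rt) should give ethyl 3,4-bis(1-tosylindol-3-yl)-1H-pyrrole-2-carboxylate F3.
   - Friedel–Crafts acetylation (Ac2O, SnCl4, CH2Cl2, 0 °C) at C5, the only free pyrrole position, should then give 15. The sulfonylated indoles are too deactivated to compete.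

2. Step 5. Condensation may stall at a ketone flanked by a fully substituted alkene carbon. The sulfonamide may add reversibly to C4, and the ketimine may hydrolyse during isolation. The fallback sets out from 8 and comes back at 10. It installs nitrogen with a small nucleophile and builds the sulfonyl group by rearrangement.
   - Hydroxylamine hydrochloride in pyridine/EtOH should give ethyl (3E)-2-(hydroxyimino)-3,4-bis(1-tosylindol-3-yl)but-3-enoate F4.
   - p-Toluenesulfinyl chloride and Et3N in CH2Cl2 at −20 °C should convert it into ethyl (3E)-2-[(p-tolylsulfinyl)oxyimino]-3,4-bis(1-tosylindol-3-yl)but-3-enoate F5.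
   - On warming to rt, F5 should rearrange by N–O homolysis and recombination at sulfur to the N-sulfonyl imine 10.

3. Step 4. The indol-3-ylboronic acid may protodeboronate, the base may hydrolyse or hydrate the α-keto ester, and transmetalation at the crowded α-position may be slow. The fallback sets out from 6 and comes back at 8. It replaces the boron nucleophile with a tin nucleophile, so no base is present.
   - Purchased 3-iodo-1-tosylindole is stannylated ((Bu3Sn)2, Pd(PPh3)4, toluene, 100 °C) to 1-tosyl-3-(tributylstannyl)indole F6.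
   - Stille coupling of F6 with 6 (Pd2(dba)3, P(2-furyl)3, NMP, 60 °C) should give 8.

Further compounds
F1 | step 7 | ethyl 5-nitro-2-oxo-3,4-bis(1-tosylindol-3-yl)pentanoate (racemic diastereomer mixture; centres erased at F3) | CCOC(=O)C(=O)C(c1cn(S(=O)(=O)c2ccc(C)cc2)c2ccccc12)C(C[N+](=O)[O-])c1cn(S(=O)(=O)c2ccc(C)cc2)c2ccccc12
F2 | step 7 | ethyl 3,4-bis(1-tosylindol-3-yl)-3,4-dihydro-2H-pyrrole-5-carboxylate (racemic diastereomer mixture; centres erased at F3) | CCOC(=O)C1=NCC(c2cn(S(=O)(=O)c3ccc(C)cc3)c3ccccc23)C1c1cn(S(=O)(=O)c2ccc(C)cc2)c2ccccc12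
F3 | step 7 | ethyl 3,4-bis(1-tosylindol-3-yl)-1H-pyrrole-2-carboxylate | CCOC(=O)c1[nH]cc(-c2cn(S(=O)(=O)c3ccc(C)cc3)c3ccccc23)c1-c1cn(S(=O)(=O)c2ccc(C)cc2)c2ccccc12
F4 | step 5 | ethyl (3E)-2-(hydroxyimino)-3,4-bis(1-tosylindol-3-yl)but-3-enoate (oxime geometry not defined) | CCOC(=O)C(=NO)/C(c1cn(S(=O)(=O)c2ccc(C)cc2)c2ccccc12)=C/c1cn(S(=O)(=O)c2ccc(C)cc2)c2ccccc12
F5 | step 5 | ethyl (3E)-2-[(p-tolylsulfinyl)oxyimino]-3,4-bis(1-tosylindol-3-yl)but-3-enoate | CCOC(=O)C(=NOS(=O)c1ccc(C)cc1)/C(c1cn(S(=O)(=O)c2ccc(C)cc2)c2ccccc12)=C/c1cn(S(=O)(=O)c2ccc(C)cc2)c2ccccc12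
F6 | step 4 | 1-tosyl-3-(tributylstannyl)indole | CCCC[Sn](CCCC)(CCCC)c1cn(S(=O)(=O)c2ccc(C)cc2)c2ccccc12
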